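**Retrosynthetic overview**
- The indole and pyrrole rings are bought intact with OMe and both Br atoms in place. The oxazole is the only ring built, and it is built last.
- Key disconnection: the oxazole N3–C4 and O1–C2 bonds. This gives an indol-3-yl chloromethyl ketone (supplies C4, C5, O1) and a pyrrole NH-imidate (supplies C2, N3).
- The chloromethyl ketone comes from C3 chloroacetylation of 6-bromo-4-methoxyindole.
- The NH-imidate comes from O-ethylation of 5-bromopyrrole-2-carboxamide with Et3OBF4.
- The plan is convergent, with no protecting groups and no redox steps.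

Assumption: the SMILES holds no stereocentre and no stereo-defined double bond, so the target is achiral and needs no enantiocontrol; 1, 2 and 4 are taken as catalogue compounds.

**Step 1**
Reactants: 1 6-bromo-4-methoxy-1H-indole; 2 chloroacetyl chloride
Product: 3 1-(6-bromo-4-methoxy-1H-indol-3-yl)-2-chloroethan-1-one
Conditions: Et2AlCl (1.5 equiv, 1 M in hexanes), CH2Cl2, 0 °C, 30 min; then 2 (1.3 equiv), 0 °C, 2 h; cold 1 M aq HCl quench
Reagents that add atoms: none
Why: Friedel–Crafts C3-acylation of a free NH-indole mediated by a dialkylaluminium chloride, in which Et2AlCl consumes HCl and keeps the Lewis acidity mild so the enamine carbon C3 is acylated without N-protection, the Br-flanked C5 and C7 stay untouched, and C–Cl, Ar–Br and OMe survive at 0 °C; no stereocentre is formed.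

**Step 2**
Reactants: 4 5-bromo-1H-pyrrole-2-carboxamide
Product: 6 ethyl 5-bromo-1H-pyrrole-2-carboximidate (free base), via imidatium tetrafluoroborate 5 (not isolated)
Conditions: Et3OBF4 (1.1 equiv), CH2Cl2, rt, 16 h; then cold sat. aq NaHCO3, extraction, used crude within a day
Reagents that add atoms: triethyloxonium tetrafluoroborate, CC[O+](CC)CC.F[B-](F)(F)F
Why: Meerwein O-alkylation of a primary amide, in which the hard oxonium ion ethylates the carbonyl oxygen (the most nucleophilic site of this vinylogous urea) rather than the non-basic pyrrole nitrogen, and cold bicarbonate frees the NH-imidate; no stereocentre is formed.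

**Step 3 (key step)**
Reactants: 3 1-(6-bromo-4-methoxy-1H-indol-3-yl)-2-chloroethan-1-one; 6 ethyl 5-bromo-1H-pyrrole-2-carboximidate
Product: 9 5-(6-bromo-4-methoxy-1H-indol-3-yl)-2-(5-bromo-1H-pyrrol-2-yl)-1,3-oxazole (breitfussin B), via iodo ketone 7 (not isolated), via N-(2-oxoethyl)imidate 8 (not isolated)
Conditions: 6 (1.4 equiv), NaI (20 mol %), 2,6-lutidine (1.5 equiv), 4 Å MS, MeCN, 60 °C, 12 h; then glacial AcOH (equal volume), 80 °C, 4 h
Reagents that add atoms: none
Why: Proposed new method: the NH-imidate acts as an O-blocked primary amide, so its only nucleophilic atom is the sp2 nitrogen (basicity close to pyridine, which the same halo ketones quaternise), and SN2 attack on the iodide-activated CH2 forms the N3–C4 bond with a base (2,6-lutidine) far too weak to deprotonate the indole or pyrrole NH; in hot AcOH the protonated imidate carbon of 8 is attacked by the strongly nucleophilic vinylogous-amide (enol) oxygen of the 3-acylindole and EtOH is expelled, which forms the O1–C2 bond and aromatises to the 2,5-disubstituted oxazole, the regiochemistry opposite to the Blümlein–Lewy amide/halo-ketone condensation; the closest known reaction types are the amidine plus alpha-halo ketone imidazole synthesis (N-alkylation, then ring closure) and the Cornforth-type closure of an enol oxygen onto an O-alkyl imidate in hot AcOH, while the intermolecular imidate/halo-ketone annulation itself is not established; no stereocentre is formed.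

**Compound list**
1 | 6-bromo-4-methoxy-1H-indole | COc1cc(Br)cc2[nH]ccc12 | starting material
2 | chloroacetyl chloride | O=C(Cl)CCl | starting material
3 | 1-(6-bromo-4-methoxy-1H-indol-3-yl)-2-chloroethan-1-one | COc1cc(Br)cc2[nH]cc(C(=O)CCl)c12 | intermediate
4 | 5-bromo-1H-pyrrole-2-carboxamide | NC(=O)c1ccc(Br)[nH]1 | starting material
5 | ethyl 5-bromo-1H-pyrrole-2-carboximidate hydrotetrafluoroborate | CCOC(=[NH2+])c1ccc(Br)[nH]1.F[B-](F)(F)F | intermediate
6 | ethyl 5-bromo-1H-pyrrole-2-carboximidate | CCOC(=N)c1ccc(Br)[nH]1 | intermediate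
7 | 1-(6-bromo-4-methoxy-1H-indol-3-yl)-2-iodoethan-1-one | COc1cc(Br)cc2[nH]cc(C(=O)CI)c12 | intermediate
8 | ethyl 5-bromo-N-[2-(6-bromo-4-methoxy-1H-indol-3-yl)-2-oxoethyl]-1H-pyrrole-2-carboximidate | CCOC(=NCC(=O)c1c[nH]c2cc(Br)cc(OC)c12)c1ccc(Br)[nH]1 | intermediate
9 | 5-(6-bromo-4-methoxy-1H-indol-3-yl)-2-(5-bromo-1H-pyrrol-2-yl)-1,3-oxazole (breitfussin B) | COc1cc(Br)cc2[nH]cc(-c3cnc(-c4ccc(Br)[nH]4)o3)c12 | target

**Total step count:** 3. **Longest linear sequence:** 2 (1 → 3 → 9, or 4 → 6 → 9).

**Steps most likely to fail**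

1. **Step 3 (proposed new annulation).**
   - Risks: N-alkylation may be slow relative to imidate decay. Halide may de-ethylate protonated 8 to the keto amide. The pyrrole nitrogen may close onto the ketone; this is disfavoured by the poorly electrophilic 3-acylindole carbonyl and by the clash with the adjacent pyrrole bromine.
   - Fallback, all known chemistry, sets out from 3 and comes back at 9. Azide displacement (NaN3, acetone/H2O, rt) gives 2-azido-1-(6-bromo-4-methoxy-1H-indol-3-yl)ethan-1-one F1. Staudinger reduction (PPh3, THF/H2O, then HCl in Et2O) gives 2-amino-1-(6-bromo-4-methoxy-1H-indol-3-yl)ethan-1-one hydrochloride F2. EDC·HCl/HOBt/iPr2NEt coupling with purchased 5-bromo-1H-pyrrole-2-carboxylic acid (O=C(O)c1ccc(Br)[nH]1) gives 5-bromo-N-[2-(6-bromo-4-methoxy-1H-indol-3-yl)-2-oxoethyl]-1H-pyrrole-2-carboxamide F3. Robinson–Gabriel cyclodehydration (POCl3, toluene, 90 °C) then closes the oxazole to 9.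

2. **Step 1.**
   - Risks: peri hindrance from the 4-OMe group, and chelation-assisted O-demethylation of the product by the aluminium Lewis acid.
   - Fallback sets out from 1 and comes back at 3. It is a metal-free Vilsmeier–Haack-type acylation. 2-Chloro-N,N-dimethylacetamide is pre-activated with POCl3 (0 °C) and then heated with 1 in 1,2-dichloroethane at 70 °C. This gives N-[1-(6-bromo-4-methoxy-1H-indol-3-yl)-2-chloroethylidene]-N-methylmethanaminium chloride F4, which aqueous NaOAc hydrolyses to 3.

3. **Step 2.**
   - Risks: poor solubility of 4 in CH2Cl2, and hydrolysis of the imidate during the bicarbonate wash.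
   - Fallback sets out from 4 and comes back at 6. Dehydration (trifluoroacetic anhydride, pyridine, 0 °C) gives 5-bromo-1H-pyrrole-2-carbonitrile F5. A Pinner reaction (dry HCl, EtOH, Et2O, 0 °C) gives crystalline ethyl 5-bromo-1H-pyrrole-2-carboximidate hydrochloride F6. This salt is filtered and neutralised with cold NaHCO3 just before use to give 6.

**Further compounds**
F1 | step 3 | 2-azido-1-(6-bromo-4-methoxy-1H-indol-3-yl)ethan-1-one | COc1cc(Br)cc2[nH]cc(C(=O)CN=[N+]=[N-])c12
F2 | step 3 | 2-amino-1-(6-bromo-4-methoxy-1H-indol-3-yl)ethan-1-one hydrochloride | COc1cc(Br)cc2[nH]cc(C(=O)C[NH3+])c12.[Cl-]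
F3 | step 3 | 5-bromo-N-[2-(6-bromo-4-methoxy-1H-indol-3-yl)-2-oxoethyl]-1H-pyrrole-2-carboxamide | COc1cc(Br)cc2[nH]cc(C(=O)CNC(=O)c3ccc(Br)[nH]3)c12
F4 | step 1 | N-[1-(6-bromo-4-methoxy-1H-indol-3-yl)-2-chloroethylidene]-N-methylmethanaminium chloride | COc1cc(Br)cc2[nH]cc(C(CCl)=[N+](C)C)c12.[Cl-]
F5 | step 2 | 5-bromo-1H-pyrrole-2-carbonitrile | N#Cc1ccc(Br)[nH]1
F6 | step 2 | ethyl 5-bromo-1H-pyrrole-2-carboximidate hydrochloride | CCOC(=[NH2+])c1ccc(Br)[nH]1.[Cl-]
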